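**Retrosynthetic overview**

- The target is the 3-bromo-12H-pyrido[1,2-a:3,4-b']diindole (rings A–E) with a methyl oxoacetate on C13. The strategy rests on C13 of ring D, which is bonded to three separable pieces (C13a of ring E, C12b and the ketoester carbonyl), while the N5–C12b bond completes rings D/E as a 2,3-disubstituted indole.
- Ring C is opened last in the retrosynthesis: the C6=C7 double bond comes from dehydrogenation and N5–C6 from a Mitsunobu closure, leading back to a 2,2'-biindole with a hydroxyethyl arm on C7a.
- Ring D is then taken apart into 5-bromo-2-iodoaniline (ring E and N5), a 2-ethynylindole (rings A/B, whose alkyne carbons become C12b and C13) and methyl chlorooxoacetate. One flask forms C13–C13a (Sonogashira), N5–C12b (ZnBr2 hydroamination) and C13–CO (acylation).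
- The ethynylindole comes from tryptophol by O-silylation, N-Boc protection, C2 lithiation/iodination, Sonogashira coupling with trimethylsilylacetylene and C-desilylation.
- Ring order: A/B and E are bought, D is formed in the key step, C is formed last.

Key step: step 6

Remark: locants follow 12H-pyrido[1,2-a:3,4-b']diindole. Ring A is the benzo ring C7b–C11a, ring B the pyrrole with N12, ring C is N5/C6/C7/C7a/C12a/C12b, ring D is N5/C12b/C13/C13a/C4a, and ring E is the brominated benzo ring. The target is achiral, so no stereocentre has to be set.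

**Route**

Step 1
Reactants: 1 tryptophol
Product: 2 3-[2-(tert-butyldimethylsilyloxy)ethyl]-1H-indole
Conditions: TBSCl (1.1 equiv), imidazole (2 equiv), DMF, 0 °C → rt
Reagents that add atoms: tert-butyldimethylsilyl chloride, CC(C)(C)[Si](C)(C)Cl
Why: Imidazole-promoted silyl ether formation at the primary alcohol is much faster than any reaction at the weakly nucleophilic indole N–H, so only oxygen should be protected.

Step 2
Reactants: 2 3-[2-(tert-butyldimethylsilyloxy)ethyl]-1H-indole
Product: 3 tert-butyl 3-[2-(tert-butyldimethylsilyloxy)ethyl]-1H-indole-1-carboxylate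
Conditions: Boc2O (1.2 equiv), DMAP (0.1 equiv), MeCN, rt
Reagents that add atoms: di-tert-butyl dicarbonate, CC(C)(C)OC(=O)OC(=O)OC(C)(C)C
Why: DMAP-catalysed carbamate formation on the indole nitrogen installs the group that directs metalation to C2 and keeps this nitrogen silent in the key step.

Step 3
Reactants: 3 tert-butyl 3-[2-(tert-butyldimethylsilyloxy)ethyl]-1H-indole-1-carboxylate
Product: 5 tert-butyl 3-[2-(tert-butyldimethylsilyloxy)ethyl]-2-iodo-1H-indole-1-carboxylate, via 2-lithioindole 4 (not isolated)
Conditions: LiN(iPr)2 (1.3 equiv), THF, −78 °C; then I2 (1.4 equiv) in THF, −78 → −40 °C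
Reagents that add atoms: iodine, II
Why: Carbamate-directed lithiation at C2 of an N-Boc indole followed by iodinolysis of the C–Li bond is a standard entry to 2-iodoindoles, and holding the anion at low temperature should suppress migration of the Boc group to C2.

Step 4
Reactants: 5 tert-butyl 3-[2-(tert-butyldimethylsilyloxy)ethyl]-2-iodo-1H-indole-1-carboxylate; 6 trimethylsilylacetylene
Product: 7 tert-butyl 3-[2-(tert-butyldimethylsilyloxy)ethyl]-2-[(trimethylsilyl)ethynyl]-1H-indole-1-carboxylate
Conditions: PdCl2(PPh3)2 (3 mol %), CuI (6 mol %), Et3N, THF, rt → 45 °C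
Reagents that add atoms: none
Why: Sonogashira coupling of the heteroaryl iodide with the silyl-capped alkyne forms the C12a–C12b bond under mild conditions, the silyl cap excluding double coupling.

Step 5
Reactants: 7 tert-butyl 3-[2-(tert-butyldimethylsilyloxy)ethyl]-2-[(trimethylsilyl)ethynyl]-1H-indole-1-carboxylate
Product: 8 tert-butyl 3-[2-(tert-butyldimethylsilyloxy)ethyl]-2-ethynyl-1H-indole-1-carboxylate
Conditions: K2CO3 (0.2 equiv), MeOH/THF 1:1, 0 °C, short reaction time
Reagents that add atoms: none
Why: Methoxide-mediated protodesilylation of the alkynyl–silicon bond is fast at 0 °C with catalytic K2CO3, conditions under which the TBS ether and the indole carbamate should persist.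

Step 6
Reactants: 8 tert-butyl 3-[2-(tert-butyldimethylsilyloxy)ethyl]-2-ethynyl-1H-indole-1-carboxylate (1.0 equiv, limiting); 9 5-bromo-2-iodoaniline (1.05 equiv); 10 methyl chlorooxoacetate (2 equiv)
Product: 13 methyl 2-{6-bromo-2-[1-(tert-butoxycarbonyl)-3-(2-(tert-butyldimethylsilyloxy)ethyl)-1H-indol-2-yl]-1H-indol-3-yl}-2-oxoacetate, via alkynylaniline 11 (not isolated), via biindole 12 (not isolated)
Conditions: PdCl2(PPh3)2 (3 mol %), CuI (5 mol %), Et3N (3 equiv), degassed toluene, rt; then ZnBr2 (2 equiv), 100 °C; then 10, 0 °C → rt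
Reagents that add atoms: none
Why: Zerovalent palladium generated in the flask inserts into the C–I bond of 9, and transmetalation from the copper acetylide of 8 followed by reductive elimination (Sonogashira coupling) forms C13–C13a to give 11. ZnBr2 with the Et3N already present then turns the aniline into a zinc anilide that adds across the alkyne in a 5-endo-dig hydroamination (N5–C12b, ring D), the known zinc-halide cycloisomerisation of free 2-alkynylanilines, leaving biindole 12 as its N-zinc salt. That zinc indolide attacks the acyl chloride through carbon C13, as in the established C3-acylation of indolylzinc halides, and loss of the C13 proton to Et3N restores the indole; no stereocentre is formed. The step needs C–I to react before C–Br, which room-temperature oxidative addition secures, and making alkyne 8 the limiting component leaves no terminal alkyne to couple with the bromide once the flask is heated. It also needs the amine and not the carbamate oxygen to add to the alkyne, and carbon and not nitrogen to be acylated; the hard zinc amide pathway (no π-acid), the zinc counter-ion and the fact that C13 is the only free nucleophilic indole carbon (the other indole is C3-substituted and N-Boc-blocked) should secure both. Any partial loss of the silyl or Boc group in this Lewis-acidic medium would be of no consequence, because step 7 removes both and would also methanolyse an oxalate formed on oxygen.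

Step 7
Reactants: 13 methyl 2-{6-bromo-2-[1-(tert-butoxycarbonyl)-3-(2-(tert-butyldimethylsilyloxy)ethyl)-1H-indol-2-yl]-1H-indol-3-yl}-2-oxoacetate
Product: 15 methyl 2-{6-bromo-2-[3-(2-hydroxyethyl)-1H-indol-2-yl]-1H-indol-3-yl}-2-oxoacetate, via N-Boc alcohol 14 (not isolated)
Conditions: HCl (3 M in MeOH), 0 → 40 °C
Reagents that add atoms: none
Why: Acid-catalysed methanolysis cleaves the primary TBS ether quickly and acidolysis of the indole carbamate (loss of isobutene and CO2) follows, while the methyl ketoester is safe because transesterification in methanol is degenerate.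

Step 8
Reactants: 15 methyl 2-{6-bromo-2-[3-(2-hydroxyethyl)-1H-indol-2-yl]-1H-indol-3-yl}-2-oxoacetate
Product: 16 methyl 2-(3-bromo-6,7-dihydro-12H-pyrido[1,2-a:3,4-b']diindol-13-yl)-2-oxoacetate
Conditions: PPh3 (1.5 equiv), DIAD (1.5 equiv), THF, 0 °C → rt
Reagents that add atoms: none
Why: In this Mitsunobu reaction the N5–H, acidified by conjugation with the C13 ketoester, is deprotonated by the PPh3/DIAD betaine and displaces the alkoxyphosphonium at C6 in a 6-exo-tet closure of ring C, whereas N12–H is less acidic and cannot reach C6.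

Step 9
Reactants: 16 methyl 2-(3-bromo-6,7-dihydro-12H-pyrido[1,2-a:3,4-b']diindol-13-yl)-2-oxoacetate
Product: 17 methyl 2-(3-bromo-12H-pyrido[1,2-a:3,4-b']diindol-13-yl)-2-oxoacetate
Conditions: DDQ (1.1 equiv), anhydrous 1,4-dioxane, rt → 60 °C
Reagents that add atoms: none
Why: DDQ dehydrogenation by hydride abstraction from C7 (benzylic to C7a and stabilised by the N12 lone pair) and loss of the C6 proton next to N5 should give the C6=C7 bond of the fully conjugated pentacycle without touching the aryl bromide, the dry solvent avoiding oxygenation at C7.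

**Compound list**

1 | tryptophol | OCCc1c[nH]c2ccccc12 | starting material
2 | 3-[2-(tert-butyldimethylsilyloxy)ethyl]-1H-indole | CC(C)(C)[Si](C)(C)OCCc1c[nH]c2ccccc12 | intermediate
3 | tert-butyl 3-[2-(tert-butyldimethylsilyloxy)ethyl]-1H-indole-1-carboxylate | CC(C)(C)OC(=O)n1cc(CCO[Si](C)(C)C(C)(C)C)c2ccccc12 | intermediate
4 | tert-butyl 3-[2-(tert-butyldimethylsilyloxy)ethyl]-2-lithio-1H-indole-1-carboxylate | [Li]c1c(CCO[Si](C)(C)C(C)(C)C)c2ccccc2n1C(=O)OC(C)(C)C | intermediate (not isolated)
5 | tert-butyl 3-[2-(tert-butyldimethylsilyloxy)ethyl]-2-iodo-1H-indole-1-carboxylate | Ic1c(CCO[Si](C)(C)C(C)(C)C)c2ccccc2n1C(=O)OC(C)(C)C | intermediate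
6 | trimethylsilylacetylene | C#C[Si](C)(C)C | starting material
7 | tert-butyl 3-[2-(tert-butyldimethylsilyloxy)ethyl]-2-[(trimethylsilyl)ethynyl]-1H-indole-1-carboxylate | C[Si](C)(C)C#Cc1c(CCO[Si](C)(C)C(C)(C)C)c2ccccc2n1C(=O)OC(C)(C)C | intermediate
8 | tert-butyl 3-[2-(tert-butyldimethylsilyloxy)ethyl]-2-ethynyl-1H-indole-1-carboxylate | C#Cc1c(CCO[Si](C)(C)C(C)(C)C)c2ccccc2n1C(=O)OC(C)(C)C | intermediate
9 | 5-bromo-2-iodoaniline | Nc1cc(Br)ccc1I | starting material
10 | methyl chlorooxoacetate | COC(=O)C(=O)Cl | starting material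
11 | tert-butyl 2-[(2-amino-4-bromophenyl)ethynyl]-3-[2-(tert-butyldimethylsilyloxy)ethyl]-1H-indole-1-carboxylate | Nc1cc(Br)ccc1C#Cc1c(CCO[Si](C)(C)C(C)(C)C)c2ccccc2n1C(=O)OC(C)(C)C | intermediate (not isolated)
12 | tert-butyl 2-(6-bromo-1H-indol-2-yl)-3-[2-(tert-butyldimethylsilyloxy)ethyl]-1H-indole-1-carboxylate (present in the flask as its N-zinc salt) | Brc1ccc2cc(-c3c(CCO[Si](C)(C)C(C)(C)C)c4ccccc4n3C(=O)OC(C)(C)C)[nH]c2c1 | intermediate (not isolated)
13 | methyl 2-{6-bromo-2-[1-(tert-butoxycarbonyl)-3-(2-(tert-butyldimethylsilyloxy)ethyl)-1H-indol-2-yl]-1H-indol-3-yl}-2-oxoacetate | COC(=O)C(=O)c1c(-c2c(CCO[Si](C)(C)C(C)(C)C)c3ccccc3n2C(=O)OC(C)(C)C)[nH]c2cc(Br)ccc12 | intermediate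
14 | methyl 2-{6-bromo-2-[1-(tert-butoxycarbonyl)-3-(2-hydroxyethyl)-1H-indol-2-yl]-1H-indol-3-yl}-2-oxoacetate | COC(=O)C(=O)c1c(-c2c(CCO)c3ccccc3n2C(=O)OC(C)(C)C)[nH]c2cc(Br)ccc12 | intermediate (not isolated)
15 | methyl 2-{6-bromo-2-[3-(2-hydroxyethyl)-1H-indol-2-yl]-1H-indol-3-yl}-2-oxoacetate | COC(=O)C(=O)c1c(-c2[nH]c3ccccc3c2CCO)[nH]c2cc(Br)ccc12 | intermediate
16 | methyl 2-(3-bromo-6,7-dihydro-12H-pyrido[1,2-a:3,4-b']diindol-13-yl)-2-oxoacetate | COC(=O)C(=O)c1c2ccc(Br)cc2n2CCc3c4ccccc4[nH]c3c12 | intermediate
17 | methyl 2-(3-bromo-12H-pyrido[1,2-a:3,4-b']diindol-13-yl)-2-oxoacetate | COC(=O)C(=O)c1c2ccc(Br)cc2n2ccc3c4ccccc4[nH]c3c12 | target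

**Step count and risk**

Total step count: 9. Longest linear sequence: 9 steps (tryptophol 1 to target 17); the other three components (6, 9, 10) are bought.

Steps most likely to fail, riskiest first:

1. Step 6. Three stages share one medium, and several things could go wrong in it. The hydroamination could stall. The Lewis acid could strip the silyl or Boc group, or steer the carbamate oxygen onto the alkyne. The acyl chloride could be consumed by the amine or react at nitrogen, and hot palladium could begin to insert into the C–Br bond. The fallback separates the three bond formations and changes how each ring-D bond is activated. It sets out from 8 and 9: the Sonogashira coupling is run alone and alkynylaniline 11 is isolated. Ring D is then closed with catalytic PdCl2(MeCN)2 in MeCN at 70 °C, where divalent palladium activates the alkyne for 5-endo-dig attack of the free amine and protodepalladation follows, and biindole 12 is isolated. Compound 12 is acylated at C13 without any metal by oxalyl chloride in Et2O at 0 °C, which should give the glyoxylyl chloride tert-butyl 2-[6-bromo-3-(2-chloro-2-oxoacetyl)-1H-indol-2-yl]-3-[2-(tert-butyldimethylsilyloxy)ethyl]-1H-indole-1-carboxylate F1. Quenching F1 with MeOH/Et3N returns the route at compound 13.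

2. Step 9. Hydride abstraction could be slow on a substrate deactivated by the ketoester, and oxygenation at C7 or oxidation beyond the pentacycle could compete. The fallback brings C6 to the aldehyde oxidation level before ring C is closed, so no dehydrogenation is needed. It sets out from 15: Dess–Martin periodinane (NaHCO3, CH2Cl2, 0 °C) should give the aldehyde methyl 2-{6-bromo-2-[3-(2-oxoethyl)-1H-indol-2-yl]-1H-indol-3-yl}-2-oxoacetate F2. With catalytic TsOH in toluene at 80 °C, N5–H adds to the aldehyde to give the hemiaminal methyl 2-(3-bromo-6-hydroxy-6,7-dihydro-12H-pyrido[1,2-a:3,4-b']diindol-13-yl)-2-oxoacetate F3 (racemic, not isolated). Dehydration of F3 gives the C6=C7 bond directly, so the fallback bypasses 16 and comes back at target 17.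

3. Step 8. The PPh3/DIAD betaine could add to the electrophilic α-ketoester carbonyl instead of activating the alcohol, or the activated alcohol could eliminate to a 3-vinylindole before the weakly nucleophilic N5 closes the ring. The fallback replaces the redox condensation by a two-stage sulfonate alkylation. It sets out from 15: MsCl/Et3N in CH2Cl2 at 0 °C should give the mesylate methyl 2-{6-bromo-2-[3-(2-(methylsulfonyloxy)ethyl)-1H-indol-2-yl]-1H-indol-3-yl}-2-oxoacetate F4. K2CO3 in DMF at rt then deprotonates the acidic N5–H, which displaces the mesylate (6-exo-tet), and the route is rejoined at compound 16.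

**Further compounds**

F1 | step 6 | tert-butyl 2-[6-bromo-3-(2-chloro-2-oxoacetyl)-1H-indol-2-yl]-3-[2-(tert-butyldimethylsilyloxy)ethyl]-1H-indole-1-carboxylate | O=C(Cl)C(=O)c1c(-c2c(CCO[Si](C)(C)C(C)(C)C)c3ccccc3n2C(=O)OC(C)(C)C)[nH]c2cc(Br)ccc12
F2 | step 9 | methyl 2-{6-bromo-2-[3-(2-oxoethyl)-1H-indol-2-yl]-1H-indol-3-yl}-2-oxoacetate | COC(=O)C(=O)c1c(-c2[nH]c3ccccc3c2CC=O)[nH]c2cc(Br)ccc12
F3 | step 9 | methyl 2-(3-bromo-6-hydroxy-6,7-dihydro-12H-pyrido[1,2-a:3,4-b']diindol-13-yl)-2-oxoacetate (racemic) | COC(=O)C(=O)c1c2ccc(Br)cc2n2C(O)Cc3c4ccccc4[nH]c3c12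
F4 | step 8 | methyl 2-{6-bromo-2-[3-(2-(methylsulfonyloxy)ethyl)-1H-indol-2-yl]-1H-indol-3-yl}-2-oxoacetate | COC(=O)C(=O)c1c(-c2[nH]c3ccccc3c2CCOS(C)(=O)=O)[nH]c2cc(Br)ccc12
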